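If the target reading stops rising, making and losing have come level, and the reading alone does not say which of the two has changed. Sunday's run can tell us, since it repeats Monday's charge with target added at the start.

all flasks: free catalyst 0.0100 M

| charge | substrate | target | time |
|---|---|---|---|
| Monday's | 0.500 M |  |  |
| Friday's | 0.250 M |  |  |
| Sunday's | 0.500 M | 0.150 M |  |
| Wednesday's | 0.250 M |  |  |
| Tuesday's | 0.200 M |  | 130 s |

- Monday's run (time / s: [target] / M): 5.8: 0.022; 18: 0.057; 34: 0.095; 53: 0.135; 76: 0.155; 100: 0.174; 130: 0.174
- Friday's run (time / s: [target] / M): 5.8: 0.009; 18: 0.038; 34: 0.061; 53: 0.083; 76: 0.095; 100: 0.104; 130: 0.115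
- Sunday's run (time / s: [target] / M): 5.8: 0.174; 18: 0.208; 34: 0.239; 53: 0.259; 76: 0.281; 100: 0.288; 130: 0.287
- Wednesday's run (time / s: [target] / M): 5.8: 0.012; 18: 0.031; 34: 0.061; 53: 0.076; 76: 0.094; 100: 0.108; 130: 0.105

(scatter of a reading: 0.004 M)

1. order of the initial rate in [substrate], near the charge of the Monday's run, the rate being that where two percent of its substrate are target (one fixed amount of target, the same in the runs compared)
2. target in the Tuesday's run at 130 s, as a share of the substrate charged

- Overall: substrate -> target, with free catalyst as catalyst.
- Constant volume, constant temperature.
- An order is taken over about fifteen percent of the charge, up and down.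

Sunday's gain at 18 s is 0.0580 M against Monday's 0.057 M, so within the scatter the added target shows no effect on the making at first. Suppose the two flasks go on making the same amount. Then Sunday's reading minus Monday's is what survives of the added target, and at 130 s that is 0.113 M of 0.150 M. Taking the loss as first order in target, we get 0.00218 s⁻¹. This is the leak, the share of the target present that disappears each second, a first-order rate constant, and it is a reading with the scatter of two readings in it.

Now Tuesday's run. Target is not made steadily: Friday's run, charged with 0.250 M against Tuesday's 0.200 M, reads 0.061 M at 34 s and gains a further 0.0540 M by 130 s. We take Tuesday's run to have the same shape and let each portion wait from the middle of its interval to the end, which gives an average wait of 82.5 s. So we expect 0.836 of what was made in Tuesday's run to be standing at the end. Our reckoning gives this factor, not the share itself.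

The forecast puts the order at 0.66, with a range from 0.5 to 0.82, because it sees Monday against Friday and Wednesday “keep a near-constant target ratio of about 1.6 at all times”. For Tuesday's run it gives 47%, with a range from 44% to 51%.

The flask gives an order of 1.0, above the forecast's high end, and 46.4% for Tuesday's run, inside the forecast's range.

    free catalyst + substrate → target + free catalyst (0.8290 L mol⁻¹ s⁻¹)
    free catalyst + substrate → spent catalyst + substrate (0.02480 L mol⁻¹ s⁻¹)
    target → decomposed product (0.002770 s⁻¹)

The leak is the step from target to decomposed product: Tuesday's run stands at 46.4% with that step and 57.4% without it. So 0.808 of its target survives, less than our 0.836. In Sunday's run the added target leaks at 3.27 × 10⁻⁴ M s⁻¹, which against Monday's rate of 0.0039 M s⁻¹ gives a ratio of 0.916. The two runs' rates, taken where the same amount has been made, stand in the ratio 0.89.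

The runs stem from a simulated flask with made-up constants, and the scatter is random.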